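Ring A of the tetralone (C4a, C5, C6, C7, C8, C8a) is a benzene ring with oxygen on the neighbouring carbons C6 and C7, sharing its C4a–C8a edge with ring B. After removal of the benzyl group and the C7 O-methyl group, C4a–C8a and C7–C8 are therefore cut together: a 4-methoxyfuran supplies C4a, C5, C6, C7 and the C7 oxygen, the alkyne of a tethered ynone supplies C8 and C8a.
The open-chain ynone is cut at C1–C8a (ethynyl Grignard reagent on a Weinreb amide), at C2–CH3, at C2 itself (inserted between C1 and C3 by Arndt–Eistert homologation), at C3–CH3 and at C4–furan (conjugate addition to an aryl acrylimide).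
Forward, the chain aryl–C4–C3–C2–C1–alkyne is joined in steps 1–11, rings B and A close together in step 12, and O-methylation, C2 equilibration and debenzylation follow in steps 13–15.
C4 and C3 come from one (R)-4-benzyloxazolidin-2-one, which delivers first the furyl group and then the methyl group to the same face; this is the 3,4-cis pattern, whereas aryl copper onto a furyl acrylimide followed by methylation would give 3,4-trans. The furan is therefore the nucleophile, metalated at the required carbon with the help of a silyl block.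
C2 is formed as both epimers and is set last, by enolate equilibration to the 2,3-trans tetralone.

Key step: step 12

Assumption: 3-methoxyfuran is bought as such; it is otherwise one copper-catalysed methoxylation (NaOMe, CuBr) away from 3-bromofuran.

Step 1
Reactants: 1 3-(benzyloxy)-4-methoxybenzaldehyde; 2 malonic acid
Product: 4 (2E)-3-[3-(benzyloxy)-4-methoxyphenyl]prop-2-enoic acid, via arylidenemalonic acid 3 (not isolated)
Conditions: pyridine, piperidine (10 mol %), 90 °C
Reagents that add atoms: none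
Why: Knoevenagel–Doebner condensation, in which the arylidene malonic acid 3 loses CO2 in hot pyridine to leave the thermodynamically preferred (E)-cinnamic acid, and no stereocentre is formed.

Step 2
Reactants: 4 (2E)-3-[3-(benzyloxy)-4-methoxyphenyl]prop-2-enoic acid; 5 (4R)-4-benzyl-1,3-oxazolidin-2-one
Product: 7 (4R)-4-benzyl-3-{(2E)-3-[3-(benzyloxy)-4-methoxyphenyl]prop-2-enoyl}-1,3-oxazolidin-2-one, via mixed pivalic anhydride 6 (not isolated)
Conditions: t-BuCOCl, Et3N, THF, −20 °C; then 5, LiCl, −20 → 23 °C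
Reagents that add atoms: none
Why: N-acylation of an oxazolidinone by the mixed-anhydride method, in which the LiCl-activated oxazolidinone attacks the unhindered cinnamoyl carbonyl of 6 and not the one shielded by the tert-butyl group.

Step 3
Reactants: 8 3-methoxyfuran
Product: 10 3-methoxy-2-(trimethylsilyl)furan, via 2-lithio-3-methoxyfuran 9 (not isolated)
Conditions: n-BuLi, THF, −78 → 0 °C; then Me3SiCl, −78 → 23 °C
Reagents that add atoms: chlorotrimethylsilane, C[Si](C)(C)Cl
Why: Directed α-lithiation of a furan followed by C-silylation: n-BuLi removes the most acidic proton, at C2 between the ring oxygen and the methoxy group, and the Me3Si group then blocks this position so that the next metalation has to take place at C5.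

Step 4
Reactants: 10 3-methoxy-2-(trimethylsilyl)furan; 7 (4R)-4-benzyl-3-{(2E)-3-[3-(benzyloxy)-4-methoxyphenyl]prop-2-enoyl}-1,3-oxazolidin-2-one
Product: 13 (4R)-4-benzyl-3-{(3R)-3-[3-(benzyloxy)-4-methoxyphenyl]-3-[4-methoxy-5-(trimethylsilyl)furan-2-yl]propanoyl}-1,3-oxazolidin-2-one, via furyllithium 11 (not isolated), via furylmagnesium bromide 12 (not isolated)
Conditions: 10 (1.6 equiv), n-BuLi, THF, 0 °C; MgBr2·OEt2, −20 °C; CuBr·SMe2 (30 mol %), then 7, THF/Me2S, −40 → −10 °C
Reagents that add atoms: none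
Why: Copper-catalysed conjugate addition of a Grignard reagent to an N-enoyl oxazolidinone: lithiation of 10 at its only free α-position and Li-to-Mg exchange give 12, and the furyl group is delivered to the β-carbon of the Mg-chelated s-cis imide on the face opposite to the 4-benzyl group, which sets the (3R) centre (C4 of the target) with the furan, not the arene, as the incoming group.

Step 5
Reactants: 13 (4R)-4-benzyl-3-{(3R)-3-[3-(benzyloxy)-4-methoxyphenyl]-3-[4-methoxy-5-(trimethylsilyl)furan-2-yl]propanoyl}-1,3-oxazolidin-2-one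
Product: 14 (4R)-4-benzyl-3-{(3R)-3-[3-(benzyloxy)-4-methoxyphenyl]-3-(4-methoxyfuran-2-yl)propanoyl}-1,3-oxazolidin-2-one
Conditions: Bu4NF, AcOH, THF, 0 → 23 °C
Reagents that add atoms: none
Why: Fluoride-induced protodesilylation of a 2-silylfuran: attack of fluoride on silicon releases the furan α-carbon, which is stabilised by the ring oxygen and the neighbouring methoxy group, and acetic acid protonates it and buffers the medium so that the imide survives.

Step 6
Reactants: 14 (4R)-4-benzyl-3-{(3R)-3-[3-(benzyloxy)-4-methoxyphenyl]-3-(4-methoxyfuran-2-yl)propanoyl}-1,3-oxazolidin-2-one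
Product: 16 (4R)-4-benzyl-3-{(2R,3R)-3-[3-(benzyloxy)-4-methoxyphenyl]-3-(4-methoxyfuran-2-yl)-2-methylpropanoyl}-1,3-oxazolidin-2-one, via imide sodium enolate 15 (not isolated)
Conditions: NaN(SiMe3)2, THF, −78 °C; then MeI, −78 → −40 °C
Reagents that add atoms: iodomethane, CI
Why: Evans enolate alkylation: NaN(SiMe3)2 gives the chelated (Z)-enolate 15 and iodomethane enters from the face opposite to the 4-benzyl group, the same face that received the furyl group, which sets the (2R) centre (C3 of the target) and with it the 3,4-cis relationship.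

Step 7
Reactants: 16 (4R)-4-benzyl-3-{(2R,3R)-3-[3-(benzyloxy)-4-methoxyphenyl]-3-(4-methoxyfuran-2-yl)-2-methylpropanoyl}-1,3-oxazolidin-2-one
Product: 18 (2R,3R)-3-[3-(benzyloxy)-4-methoxyphenyl]-3-(4-methoxyfuran-2-yl)-2-methylpropanoic acid, via lithium peroxycarboxylate 17 (not isolated)
Conditions: LiOH, H2O2, THF/H2O, 0 °C; then Na2SO3; NaHSO4 (aq) to pH 4
Reagents that add atoms: hydrogen peroxide, OO
Why: Hydroperoxide cleavage of an N-acyl oxazolidinone: LiOOH attacks the exocyclic carbonyl selectively even in this hindered imide, sulfite reduces the peroxy acid salt 17, and the α-centre should not epimerise under these conditions while the auxiliary is recovered.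

Step 8
Reactants: 18 (2R,3R)-3-[3-(benzyloxy)-4-methoxyphenyl]-3-(4-methoxyfuran-2-yl)-2-methylpropanoic acid
Product: 20 (3R,4R)-4-[3-(benzyloxy)-4-methoxyphenyl]-1-diazo-4-(4-methoxyfuran-2-yl)-3-methylbutan-2-one, via mixed carbonic anhydride 19 (not isolated)
Conditions: i-BuOCOCl, N-methylmorpholine, THF, −15 °C; then CH2N2, Et2O, −15 → 0 °C
Reagents that add atoms: diazomethane, C=[N+]=[N-]
Why: First half of the Arndt–Eistert homologation: the acid is activated at low temperature as the isobutyl carbonic anhydride 19, without an acid chloride or HCl that would endanger the methoxyfuran, and diazomethane is acylated to the α-diazoketone with the α-centre intact.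

Step 9
Reactants: 20 (3R,4R)-4-[3-(benzyloxy)-4-methoxyphenyl]-1-diazo-4-(4-methoxyfuran-2-yl)-3-methylbutan-2-one
Product: 22 (3S,4R)-4-[3-(benzyloxy)-4-methoxyphenyl]-N-methoxy-4-(4-methoxyfuran-2-yl)-N,3-dimethylbutanamide, via ketene 21 (not isolated)
Conditions: PhCO2Ag (10 mol %), Et3N, MeNH(OMe)·HCl, THF, 23 °C, dark
Reagents that add atoms: N,O-dimethylhydroxylamine hydrochloride, CNOC.Cl
Why: Wolff rearrangement: silver-catalysed loss of N2 with 1,2-shift of the stereogenic carbon (future C3, retention of configuration, the descriptor changes only because the priorities change) gives ketene 21, which N,O-dimethylhydroxylamine traps as the homologated Weinreb amide, so that the inserted CH2 becomes C2 of the target.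

Step 10
Reactants: 22 (3S,4R)-4-[3-(benzyloxy)-4-methoxyphenyl]-N-methoxy-4-(4-methoxyfuran-2-yl)-N,3-dimethylbutanamide
Product: 24 (2RS,3R,4R)-4-[3-(benzyloxy)-4-methoxyphenyl]-N-methoxy-4-(4-methoxyfuran-2-yl)-N,2,3-trimethylbutanamide, via amide lithium enolate 23 (not isolated)
Conditions: LiN(i-Pr)2, THF, −78 °C; then MeI, −78 → −30 °C
Reagents that add atoms: iodomethane, CI
Why: α-Alkylation of an amide enolate: LiN(i-Pr)2 at −78 °C forms the (Z)-enolate 23, which iodomethane methylates at the future C2; this centre is formed without useful control, both epimers are carried on, and it is settled in step 14.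

Step 11
Reactants: 24 (2RS,3R,4R)-4-[3-(benzyloxy)-4-methoxyphenyl]-N-methoxy-4-(4-methoxyfuran-2-yl)-N,2,3-trimethylbutanamide; 25 ethynylmagnesium bromide
Product: 26 (4RS,5R,6R)-6-[3-(benzyloxy)-4-methoxyphenyl]-6-(4-methoxyfuran-2-yl)-4,5-dimethylhex-1-yn-3-one
Conditions: 25 (3 equiv), THF, 0 → 23 °C; cold aqueous work-up
Reagents that add atoms: none
Why: Weinreb ketone synthesis: the chelated magnesium hemiaminal formed from 24 and ethynylmagnesium bromide is stable until work-up, so that a single ethynyl group is introduced and the terminal ynone is released only on cold aqueous quench.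

Step 12
Reactants: 26 (4RS,5R,6R)-6-[3-(benzyloxy)-4-methoxyphenyl]-6-(4-methoxyfuran-2-yl)-4,5-dimethylhex-1-yn-3-one
Product: 28 (2RS,3R,4R)-4-[3-(benzyloxy)-4-methoxyphenyl]-7-hydroxy-6-methoxy-2,3-dimethyl-3,4-dihydronaphthalen-1(2H)-one, via oxanorbornadiene 27 (not isolated)
Conditions: toluene (0.01 M), 90 °C; then pyridinium p-toluenesulfonate (5 mol %), 23 °C
Reagents that add atoms: none
Why: The 4-methoxyfuran of 26 (diene carbons that become C4a, C5, C6 and C7) and the ynone alkyne (C8a and C8) are joined by a four-atom tether, so that a concerted, asynchronous intramolecular [4+2] cycloaddition forms C4a–C8a and C7–C8 and gives 7-oxanorbornadiene 27; the closest known reaction type is the intramolecular Diels–Alder reaction of furans with tethered alkynones followed by ring-opening aromatisation of the oxanorbornadiene to a phenol. Ring B, six-membered, closes through the tether as the ring fused to the cycloadduct (bond C4a–C8a, with the carbonyl group inside the new ring), and ring A is the six-membered carbocycle assembled from the four furan carbons and the two alkyne carbons. Heterolysis of the C4a–O bridge bond, which leaves a cation that is an oxocarbenium ion through the C6 methoxy group, followed by loss of the C7 proton, opens 27 to the C7 phenol, which is aromatic ring A with oxygen at C6 and C7. No lasting stereocentre is created, because the two bridgeheads of 27 (either bridge face may form, 27 is drawn as one of them) vanish on aromatisation while C3 and C4 are not touched and C2 stays epimeric. The step needs regioselectivity in the cycloaddition, which the tether secures because only the furan carbon bearing the chain can reach the carbonyl-bound alkyne carbon and the most nucleophilic furan carbon then meets the electrophilic alkyne terminus, and it needs the right sense of bridge opening, which the position of the methoxy group secures. The acid catalyst is added only once the furan has been consumed and serves to complete the opening of any 27 that persists.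

Step 13
Reactants: 28 (2RS,3R,4R)-4-[3-(benzyloxy)-4-methoxyphenyl]-7-hydroxy-6-methoxy-2,3-dimethyl-3,4-dihydronaphthalen-1(2H)-one
Product: 30 (2RS,3R,4R)-4-[3-(benzyloxy)-4-methoxyphenyl]-6,7-dimethoxy-2,3-dimethyl-3,4-dihydronaphthalen-1(2H)-one, via potassium phenoxide 29 (not isolated)
Conditions: MeI, K2CO3, acetone, 50 °C
Reagents that add atoms: iodomethane, CI
Why: Williamson ether synthesis: K2CO3 deprotonates only the phenol, and the phenoxide 29 is methylated by iodomethane while the ketone, which carbonate in acetone does not enolise, is left alone.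

Step 14
Reactants: 30 (2RS,3R,4R)-4-[3-(benzyloxy)-4-methoxyphenyl]-6,7-dimethoxy-2,3-dimethyl-3,4-dihydronaphthalen-1(2H)-one
Product: 32 (2S,3R,4R)-4-[3-(benzyloxy)-4-methoxyphenyl]-6,7-dimethoxy-2,3-dimethyl-3,4-dihydronaphthalen-1(2H)-one, via tetralone sodium enolate 31 (not isolated)
Conditions: NaOMe (0.3 equiv), MeOH/THF, 23 °C
Reagents that add atoms: none
Why: Base-mediated epimerisation of a ketone α-centre through its enolate 31 under thermodynamic control: in the 3,4-cis series with a pseudoaxial aryl group at C4 the C2 methyl group is equatorial only in the 2,3-trans isomer, so that reversible protonation should converge both epimers on the (2S) configuration, the only stereocentre that is touched.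

Step 15
Reactants: 32 (2S,3R,4R)-4-[3-(benzyloxy)-4-methoxyphenyl]-6,7-dimethoxy-2,3-dimethyl-3,4-dihydronaphthalen-1(2H)-one
Product: 33 (2S,3R,4R)-4-(3-hydroxy-4-methoxyphenyl)-6,7-dimethoxy-2,3-dimethyl-3,4-dihydronaphthalen-1(2H)-one
Conditions: H2 (1 atm), Pd/C (10 wt %), EtOAc, 23 °C
Reagents that add atoms: none
Why: Hydrogenolysis of a benzyl aryl ether over Pd/C, which under neutral conditions at 1 atm is faster than reduction of the aryl ketone and frees the phenol of the pendant ring.

Compound list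
1 | 3-(benzyloxy)-4-methoxybenzaldehyde | COc1ccc(C=O)cc1OCc1ccccc1 | starting material
2 | malonic acid | OC(=O)CC(=O)O | starting material
3 | 2-{[3-(benzyloxy)-4-methoxyphenyl]methylidene}propanedioic acid | COc1ccc(C=C(C(=O)O)C(=O)O)cc1OCc1ccccc1 | intermediate
4 | (2E)-3-[3-(benzyloxy)-4-methoxyphenyl]prop-2-enoic acid | COc1ccc(/C=C/C(=O)O)cc1OCc1ccccc1 | intermediate
5 | (4R)-4-benzyl-1,3-oxazolidin-2-one | O=C1N[C@H](Cc2ccccc2)CO1 | starting material
6 | (2E)-3-[3-(benzyloxy)-4-methoxyphenyl]prop-2-enoic 2,2-dimethylpropanoic anhydride | COc1ccc(/C=C/C(=O)OC(=O)C(C)(C)C)cc1OCc1ccccc1 | intermediate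
7 | (4R)-4-benzyl-3-{(2E)-3-[3-(benzyloxy)-4-methoxyphenyl]prop-2-enoyl}-1,3-oxazolidin-2-one | COc1ccc(/C=C/C(=O)N2[C@H](Cc3ccccc3)COC2=O)cc1OCc1ccccc1 | intermediate
8 | 3-methoxyfuran | COc1ccoc1 | starting material
9 | (3-methoxyfuran-2-yl)lithium | [Li]c1occc1OC | intermediate
10 | 3-methoxy-2-(trimethylsilyl)furan | COc1ccoc1[Si](C)(C)C | intermediate
11 | [4-methoxy-5-(trimethylsilyl)furan-2-yl]lithium | [Li]c1cc(OC)c([Si](C)(C)C)o1 | intermediate
12 | bromo[4-methoxy-5-(trimethylsilyl)furan-2-yl]magnesium | Br[Mg]c1cc(OC)c([Si](C)(C)C)o1 | intermediate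
13 | (4R)-4-benzyl-3-{(3R)-3-[3-(benzyloxy)-4-methoxyphenyl]-3-[4-methoxy-5-(trimethylsilyl)furan-2-yl]propanoyl}-1,3-oxazolidin-2-one | COc1ccc([C@@H](CC(=O)N2[C@H](Cc3ccccc3)COC2=O)c2cc(OC)c([Si](C)(C)C)o2)cc1OCc1ccccc1 | intermediate
14 | (4R)-4-benzyl-3-{(3R)-3-[3-(benzyloxy)-4-methoxyphenyl]-3-(4-methoxyfuran-2-yl)propanoyl}-1,3-oxazolidin-2-one | COc1ccc([C@@H](CC(=O)N2[C@H](Cc3ccccc3)COC2=O)c2cc(OC)co2)cc1OCc1ccccc1 | intermediate
15 | sodium (Z)-enolate of 14 | [Na+].[O-]/C(=C\[C@H](c1ccc(OC)c(OCc2ccccc2)c1)c1cc(OC)co1)N1C(=O)OC[C@H]1Cc1ccccc1 | intermediate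
16 | (4R)-4-benzyl-3-{(2R,3R)-3-[3-(benzyloxy)-4-methoxyphenyl]-3-(4-methoxyfuran-2-yl)-2-methylpropanoyl}-1,3-oxazolidin-2-one | COc1ccc([C@H](c2cc(OC)co2)[C@@H](C)C(=O)N2[C@H](Cc3ccccc3)COC2=O)cc1OCc1ccccc1 | intermediate
17 | lithium (2R,3R)-3-[3-(benzyloxy)-4-methoxyphenyl]-3-(4-methoxyfuran-2-yl)-2-methylpropaneperoxoate | COc1ccc([C@H](c2cc(OC)co2)[C@@H](C)C(=O)O[O-])cc1OCc1ccccc1.[Li+] | intermediate
18 | (2R,3R)-3-[3-(benzyloxy)-4-methoxyphenyl]-3-(4-methoxyfuran-2-yl)-2-methylpropanoic acid | COc1ccc([C@H](c2cc(OC)co2)[C@@H](C)C(=O)O)cc1OCc1ccccc1 | intermediate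
19 | isobutyl carbonic mixed anhydride of 18 | COc1ccc([C@H](c2cc(OC)co2)[C@@H](C)C(=O)OC(=O)OCC(C)C)cc1OCc1ccccc1 | intermediate
20 | (3R,4R)-4-[3-(benzyloxy)-4-methoxyphenyl]-1-diazo-4-(4-methoxyfuran-2-yl)-3-methylbutan-2-one | COc1ccc([C@H](c2cc(OC)co2)[C@@H](C)C(=O)C=[N+]=[N-])cc1OCc1ccccc1 | intermediate
21 | (3R,4R)-4-[3-(benzyloxy)-4-methoxyphenyl]-4-(4-methoxyfuran-2-yl)-3-methylbut-1-en-1-one (ketene) | COc1ccc([C@H](c2cc(OC)co2)[C@@H](C)C=C=O)cc1OCc1ccccc1 | intermediate
22 | (3S,4R)-4-[3-(benzyloxy)-4-methoxyphenyl]-N-methoxy-4-(4-methoxyfuran-2-yl)-N,3-dimethylbutanamide | COc1ccc([C@H](c2cc(OC)co2)[C@@H](C)CC(=O)N(C)OC)cc1OCc1ccccc1 | intermediate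
23 | lithium (Z)-enolate of 22 | COc1ccc([C@H](c2cc(OC)co2)[C@@H](C)/C=C(\[O-])N(C)OC)cc1OCc1ccccc1.[Li+] | intermediate
24 | (2RS,3R,4R)-4-[3-(benzyloxy)-4-methoxyphenyl]-N-methoxy-4-(4-methoxyfuran-2-yl)-N,2,3-trimethylbutanamide (both C2 epimers) | COc1ccc([C@H](c2cc(OC)co2)[C@@H](C)C(C)C(=O)N(C)OC)cc1OCc1ccccc1 | intermediate
25 | ethynylmagnesium bromide | C#C[Mg]Br | starting material
26 | (4RS,5R,6R)-6-[3-(benzyloxy)-4-methoxyphenyl]-6-(4-methoxyfuran-2-yl)-4,5-dimethylhex-1-yn-3-one (both C4 epimers) | COc1ccc([C@H](c2cc(OC)co2)[C@@H](C)C(C)C(=O)C#C)cc1OCc1ccccc1 | intermediate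
27 | 7-oxanorbornadiene cycloadduct of 26 (oxygen bridge from C4a to C7, double bonds C5=C6 and C8=C8a, one bridge diastereomer drawn) | COC1=C[C@]23O[C@H]1C=C2C(=O)C(C)[C@H](C)[C@@H]3c1ccc(OC)c(OCc2ccccc2)c1 | intermediate
28 | (2RS,3R,4R)-4-[3-(benzyloxy)-4-methoxyphenyl]-7-hydroxy-6-methoxy-2,3-dimethyl-3,4-dihydronaphthalen-1(2H)-one (both C2 epimers) | COc1ccc([C@@H]2c3cc(OC)c(O)cc3C(=O)C(C)[C@@H]2C)cc1OCc1ccccc1 | intermediate
29 | potassium phenoxide of 28 | COc1ccc([C@@H]2c3cc(OC)c([O-])cc3C(=O)C(C)[C@@H]2C)cc1OCc1ccccc1.[K+] | intermediate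
30 | (2RS,3R,4R)-4-[3-(benzyloxy)-4-methoxyphenyl]-6,7-dimethoxy-2,3-dimethyl-3,4-dihydronaphthalen-1(2H)-one (both C2 epimers) | COc1ccc([C@@H]2c3cc(OC)c(OC)cc3C(=O)C(C)[C@@H]2C)cc1OCc1ccccc1 | intermediate
31 | sodium enolate of 30 (C1–C2) | COc1ccc([C@@H]2c3cc(OC)c(OC)cc3C([O-])=C(C)[C@@H]2C)cc1OCc1ccccc1.[Na+] | intermediate
32 | (2S,3R,4R)-4-[3-(benzyloxy)-4-methoxyphenyl]-6,7-dimethoxy-2,3-dimethyl-3,4-dihydronaphthalen-1(2H)-one | COc1ccc([C@@H]2c3cc(OC)c(OC)cc3C(=O)[C@@H](C)[C@@H]2C)cc1OCc1ccccc1 | intermediate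
33 | (2S,3R,4R)-4-(3-hydroxy-4-methoxyphenyl)-6,7-dimethoxy-2,3-dimethyl-3,4-dihydronaphthalen-1(2H)-one (CNP0170223.1) | COc1ccc([C@@H]2c3cc(OC)c(OC)cc3C(=O)[C@@H](C)[C@@H]2C)cc1O | target

Total step count: 15. Longest linear sequence: 14 steps (steps 1, 2 and 4–15, from 1).

Steps most likely to fail

Step 4. What may go wrong: incomplete metalation of 10 at C5, or slow transfer of the heteroaryl group from copper to the electron-rich acrylimide, so that direct attack on the imide carbonyls and loss of facial selectivity at the higher temperature then needed take over. Fallback: the arene becomes the nucleophile, and the two centres are set by two auxiliaries of opposite configuration, because one auxiliary with this pairing would give the 3,4-trans series. It sets out from malonic acid 2 and comes back at 14. Bought 4-bromofuran-2-carbaldehyde and 2 (pyridine, piperidine, 90 °C) give, through 2-[(4-bromofuran-2-yl)methylidene]propanedioic acid F1, (2E)-3-(4-bromofuran-2-yl)prop-2-enoic acid F2. Ullmann-type methoxylation of its sodium salt (NaOMe, CuBr 10 mol %, MeOH/DMF, 100 °C) gives (2E)-3-(4-methoxyfuran-2-yl)prop-2-enoic acid F3, which is joined through its mixed pivalic anhydride F4 to bought (4S)-4-benzyl-1,3-oxazolidin-2-one to give (4S)-4-benzyl-3-[(2E)-3-(4-methoxyfuran-2-yl)prop-2-enoyl]-1,3-oxazolidin-2-one F5. Bought 5-bromo-2-methoxyphenol is benzylated (BnBr, K2CO3, DMF) to 2-(benzyloxy)-4-bromo-1-methoxybenzene F6 and turned with Mg into [3-(benzyloxy)-4-methoxyphenyl]magnesium bromide F7. With CuBr·SMe2 this adds to F5 on the face opposite to the benzyl group and should give (4S)-4-benzyl-3-{(3R)-3-[3-(benzyloxy)-4-methoxyphenyl]-3-(4-methoxyfuran-2-yl)propanoyl}-1,3-oxazolidin-2-one F8. Cleavage with LiOH/H2O2, through lithium (3R)-3-[3-(benzyloxy)-4-methoxyphenyl]-3-(4-methoxyfuran-2-yl)propaneperoxoate F9, gives (3R)-3-[3-(benzyloxy)-4-methoxyphenyl]-3-(4-methoxyfuran-2-yl)propanoic acid F10. Acylation of 5 through the mixed pivalic anhydride of this acid F11 then gives 14.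

Step 12. What may go wrong: the terminal ynone is consumed by oligomerisation or by conjugate addition of nucleophiles (the hydroxylamine liberated in step 11, the product phenol) faster than it cyclises, or the cycloaddition needs a temperature that the unprotected alkyne does not survive. Fallback: the alkyne terminus is capped and uncapped only after ring A is aromatic. It sets out from 24 and comes back at 28. Me3SiC≡CLi (THF, −78 → 0 °C) turns 24 into (4RS,5R,6R)-6-[3-(benzyloxy)-4-methoxyphenyl]-6-(4-methoxyfuran-2-yl)-4,5-dimethyl-1-(trimethylsilyl)hex-1-yn-3-one F12, which can be heated longer and hotter (toluene, 110 °C). The same cycloaddition and bridge opening lead through the 8-silyl oxanorbornadiene F13 to (2RS,3R,4R)-4-[3-(benzyloxy)-4-methoxyphenyl]-7-hydroxy-6-methoxy-2,3-dimethyl-8-(trimethylsilyl)-3,4-dihydronaphthalen-1(2H)-one F14. CF3CO2H (CH2Cl2, 0 °C) removes the aryl silane next to the phenol by ipso-protodesilylation and gives 28.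

Step 10. What may go wrong: LiN(i-Pr)2 attacks the N-methoxy group instead of the α-position (E2 loss of formaldehyde to the N-methyl amide), or the enolate is methylated twice. Fallback: the methyl group is put on an ester and the Weinreb amide is made afterwards. It sets out from 20 and comes back at 24. Wolff rearrangement of 20 in methanol (PhCO2Ag, Et3N, MeOH) gives, through ketene 21, methyl (3S,4R)-4-[3-(benzyloxy)-4-methoxyphenyl]-4-(4-methoxyfuran-2-yl)-3-methylbutanoate F15. LiN(i-Pr)2 and MeI give methyl (2RS,3R,4R)-4-[3-(benzyloxy)-4-methoxyphenyl]-4-(4-methoxyfuran-2-yl)-2,3-dimethylbutanoate F16, and MeNH(OMe)·HCl with i-PrMgCl (THF, −20 °C) converts this ester into 24.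

Further compounds
F1 | step 4 | 2-[(4-bromofuran-2-yl)methylidene]propanedioic acid | OC(=O)C(=Cc1cc(Br)co1)C(=O)O
F2 | step 4 | (2E)-3-(4-bromofuran-2-yl)prop-2-enoic acid | OC(=O)/C=C/c1cc(Br)co1
F3 | step 4 | (2E)-3-(4-methoxyfuran-2-yl)prop-2-enoic acid | COc1coc(/C=C/C(=O)O)c1
F4 | step 4 | (2E)-3-(4-methoxyfuran-2-yl)prop-2-enoic 2,2-dimethylpropanoic anhydride | COc1coc(/C=C/C(=O)OC(=O)C(C)(C)C)c1
F5 | step 4 | (4S)-4-benzyl-3-[(2E)-3-(4-methoxyfuran-2-yl)prop-2-enoyl]-1,3-oxazolidin-2-one | COc1coc(/C=C/C(=O)N2[C@@H](Cc3ccccc3)COC2=O)c1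
F6 | step 4 | 2-(benzyloxy)-4-bromo-1-methoxybenzene | COc1ccc(Br)cc1OCc1ccccc1
F7 | step 4 | [3-(benzyloxy)-4-methoxyphenyl]magnesium bromide | COc1ccc([Mg]Br)cc1OCc1ccccc1
F8 | step 4 | (4S)-4-benzyl-3-{(3R)-3-[3-(benzyloxy)-4-methoxyphenyl]-3-(4-methoxyfuran-2-yl)propanoyl}-1,3-oxazolidin-2-one | COc1ccc([C@@H](CC(=O)N2[C@@H](Cc3ccccc3)COC2=O)c2cc(OC)co2)cc1OCc1ccccc1
F9 | step 4 | lithium (3R)-3-[3-(benzyloxy)-4-methoxyphenyl]-3-(4-methoxyfuran-2-yl)propaneperoxoate | COc1ccc([C@@H](CC(=O)O[O-])c2cc(OC)co2)cc1OCc1ccccc1.[Li+]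
F10 | step 4 | (3R)-3-[3-(benzyloxy)-4-methoxyphenyl]-3-(4-methoxyfuran-2-yl)propanoic acid | COc1ccc([C@@H](CC(=O)O)c2cc(OC)co2)cc1OCc1ccccc1
F11 | step 4 | (3R)-3-[3-(benzyloxy)-4-methoxyphenyl]-3-(4-methoxyfuran-2-yl)propanoic 2,2-dimethylpropanoic anhydride | COc1ccc([C@@H](CC(=O)OC(=O)C(C)(C)C)c2cc(OC)co2)cc1OCc1ccccc1
F12 | step 12 | (4RS,5R,6R)-6-[3-(benzyloxy)-4-methoxyphenyl]-6-(4-methoxyfuran-2-yl)-4,5-dimethyl-1-(trimethylsilyl)hex-1-yn-3-one | COc1ccc([C@H](c2cc(OC)co2)[C@@H](C)C(C)C(=O)C#C[Si](C)(C)C)cc1OCc1ccccc1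
F13 | step 12 | 8-(trimethylsilyl)-7-oxanorbornadiene cycloadduct of F12 (one bridge diastereomer drawn) | COC1=C[C@]23O[C@H]1C([Si](C)(C)C)=C2C(=O)C(C)[C@H](C)[C@@H]3c1ccc(OC)c(OCc2ccccc2)c1
F14 | step 12 | (2RS,3R,4R)-4-[3-(benzyloxy)-4-methoxyphenyl]-7-hydroxy-6-methoxy-2,3-dimethyl-8-(trimethylsilyl)-3,4-dihydronaphthalen-1(2H)-one | COc1ccc([C@@H]2c3cc(OC)c(O)c([Si](C)(C)C)c3C(=O)C(C)[C@@H]2C)cc1OCc1ccccc1
F15 | step 10 | methyl (3S,4R)-4-[3-(benzyloxy)-4-methoxyphenyl]-4-(4-methoxyfuran-2-yl)-3-methylbutanoate | COc1ccc([C@H](c2cc(OC)co2)[C@@H](C)CC(=O)OC)cc1OCc1ccccc1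
F16 | step 10 | methyl (2RS,3R,4R)-4-[3-(benzyloxy)-4-methoxyphenyl]-4-(4-methoxyfuran-2-yl)-2,3-dimethylbutanoate | COc1ccc([C@H](c2cc(OC)co2)[C@@H](C)C(C)C(=O)OC)cc1OCc1ccccc1
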